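A point of links in cedar or larch was 0.0100 M, a percent of c(first end groups) = 1.0 M, so I asked which charges could move a point.

| setting | violet | blue | cedar | larch |
|---|---|---|---|---|
| first end groups | 1 M | 1 M | 1.0 M | 1.0 M |
| second end groups | 0.70 M | 1.5 M | 2.00 M | 0.950 M |
| one-sided end groups | 0.020 M | 0.020 M | 0.0200 M | 0.0200 M |
| protic impurity | 0.10 M | 0.10 M | 0.100 M | 0.100 M |
| remark | run made earlier | run made earlier |  |  |
| time |  |  | 2.5 h | 8.0 h |

- violet (time / h: links / %): 0.667: 49.8; 1.00: 55.0; 1.33: 59.3; 2.50: 63.5; 3.00: 64.6; 5.00: 65.7; 8.00: 65.7
- blue (time / h: links / %): 0.417: 68.4; 1.33: 90.2; 2.50: 96.6; 3.00: 97.3; 5.00: 96.7; 6.00: 97.6; 8.00: 96.9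

(readings scatter by 0.5 percentage points)

* the winner by amount of links, in percent of the first end groups charged; "neither" if no more than 2 percentage points parts them (cedar / larch / neither)
* how much links is there at the end, in percent of the first end groups charged: cedar
* how much links is there at the end, in percent of the first end groups charged: larch

1. I began with c(one-sided end groups). Blue had second end groups in excess, yet it read 96.9% after 8.00 h, so I took each one-sided end group to cap a first end group. An error of 0.0100 M would then shift cedar by 1.00% of the first end groups.
2. In cedar, c(protic impurity) = 0.100 M was less than the excess of second end groups, 1.00 M, so I let it pass there.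
3. In larch, c(second end groups) counted one for one, and so did whatever second end groups were lost without forming links.
4. The number I carried was the capping share 2.00%, c(one-sided end groups) over c(first end groups). It left 0.980 M of first end groups for links.
5. For cedar I therefore reckoned 98.0%. Blue read 96.6% at 2.50 h and stayed near there, so I expected 2.5 h to be long enough.
6. Larch had less second end groups than that free amount, which made them the limiting reagent. Violet, the same case, read 65.7% at 8.00 h, which put its loss, as a reading, at 0.0430 M of them.
7. I assumed this loss grows with the logarithm of the thinning of first end groups, which gave 0.0387 M per unit of logarithm.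
8. A first guess of 0.0860 M lost in larch left 0.116 M of first end groups. The logarithm then gave a loss of 0.0827 M, so I reckoned larch at 86.7%.

The forecast, which judged that “The protic impurity has no clear effect on the plateaus”, named cedar, with 98.3% for cedar and 84.5% for larch, which is lower than my larch figure.

The flask gave cedar: cedar 97.8%, larch 85.9%.

    first end groups + one-sided end groups → capped ends (k = 0.710 M⁻¹ min⁻¹)
    second end groups + protic impurity → quenched reagent (k = 0.00980 M⁻¹ min⁻¹)
    first end groups + second end groups → links (k = 0.0500 M⁻¹ min⁻¹)
    2 second end groups → self-condensation product (k = 0.00190 M⁻¹ min⁻¹)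

Capped ends stood at 2.00% in cedar, against a capping share of 2.00%, and my larch figure of 86.7% stood against 85.9%. The neighbouring flask was cedar with c(first end groups) = 0.25 M. Its capping share was 8.00%, so I reckoned links at 92.0%. It gave 93.2%, with capped ends at 6.83%, first end groups down to 0.0091%, and 15% of its one-sided end groups still there.

All runs were generated by integration from invented constants, and the scatter is random.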